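**Strategy.** Everything rests on opening one O1–C bond of the oxolane, which leads back to an acyclic 1,4-diaryl-2,3-dimethylbutane-1,4-diol. The key step exploits two features: C2 (carrying ring B) and C5 (carrying ring A) each stand benzylic to a ring whose oxygen is para, so their C–O bonds open to stabilised cations and close again, and the cis methyls on C3 and C4 make the isomer with both aryls on the opposite face the energy minimum. A single acid treatment thus closes the ring and fixes C2 and C5 together. The precursor is the tribenzyl-protected diol 22, configured only at C3, C4 and the side-chain carbon Cα and epimeric at both carbinols.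

Key step: step 11

Locants: oxolane O1, C2 (ring B), C3 and C4 (methyls), C5 (ring A). Ring A is the phenol carrying the side chain, ring B the 4-hydroxyphenyl on C2, ring C the 4-hydroxyphenyl of the side chain, and Cα the side-chain stereocentre. The target is (2S,3S,4R,5R,αR).

Assumption 1: quinine is taken to open anhydride 2 to the (2S,3R) half-ester 3; if the sense proves opposite, quinidine (its pseudo-enantiomer) is used instead and nothing else changes.

Assumption 2: the (S)-configured ligand of step 8 is taken to give the (R)-alkane, as expected for (E)-1,2-diarylpropenes; if not, the (R)-ligand is used.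

**Step 1**
Reactants: 1 meso-2,3-dimethylsuccinic acid
Product: 2 meso-2,3-dimethylsuccinic anhydride (cis-3,4-dimethyloxolane-2,5-dione)
Conditions: AcCl (neat), reflux, 3 h; evaporation
Reagents that add atoms: none
Why: Cyclodehydration of the 1,4-diacid by acetyl chloride (mixed anhydride, then intramolecular acyl transfer) should give the five-membered anhydride without base, so the two methyl-bearing centres keep their meso (cis) relationship and no stereocentre is created.

**Step 2**
Reactants: 2 meso-2,3-dimethylsuccinic anhydride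
Product: 3 (2S,3R)-4-methoxy-2,3-dimethyl-4-oxobutanoic acid
Conditions: quinine (1.1 equiv), MeOH (3 equiv), toluene, −55 °C; 2 M HCl work-up
Reagents that add atoms: methanol, CO
Why: Alkaloid-mediated desymmetrising alcoholysis of a meso anhydride: the quinine–methanol complex should attack one of the two enantiotopic carbonyl groups, so no centre is formed but the absolute sense of the C3/C4 pair (3S,4R in the oxolane) is fixed here.

**Step 3**
Reactants: 3 (2S,3R)-4-methoxy-2,3-dimethyl-4-oxobutanoic acid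
Product: 5 methyl (2R,3S)-4-[methoxy(methyl)amino]-2,3-dimethyl-4-oxobutanoate, via acyl imidazole 4 (not isolated)
Conditions: 1,1'-carbonyldiimidazole (CDI, 1.1 equiv), CH2Cl2, 0 °C → rt; then MeNHOMe·HCl (1.5 equiv), rt
Reagents that add atoms: N,O-dimethylhydroxylamine hydrochloride, CNOC.Cl
Why: Amide formation through an acyl imidazole (CDI coupling) runs without strong base or an acid chloride, so the α-centre should not epimerise and the ester and activated acyl ends cannot exchange, which would racemise the half-ester.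

**Step 4**
Reactants: 5 methyl (2R,3S)-4-[methoxy(methyl)amino]-2,3-dimethyl-4-oxobutanoate; 6 1-(benzyloxy)-4-bromobenzene
Product: 9 methyl (2R,3S)-4-[4-(benzyloxy)phenyl]-2,3-dimethyl-4-oxobutanoate, via aryl Grignard reagent 7 (not isolated), via chelated tetrahedral adduct 8 (not isolated)
Conditions: 6, Mg, THF, 40 °C; then 5, THF, −20 → 0 °C; sat. aq NH4Cl
Reagents that add atoms: none
Why: Weinreb ketone synthesis: the aryl Grignard reagent should add to the N-methoxy-N-methylamide in preference to the α-branched methyl ester, and adduct 8 stays chelated until the quench, so the ketone meets neither excess nucleophile nor base and the adjacent centre is kept.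

**Step 5**
Reactants: 9 methyl (2R,3S)-4-[4-(benzyloxy)phenyl]-2,3-dimethyl-4-oxobutanoate
Product: 11 (3R,4S)-5-[4-(benzyloxy)phenyl]-3,4-dimethyloxolan-2-one (3,4-cis; both C5 epimers), via hydroxy ester 10 (not isolated)
Conditions: NaBH4, MeOH, 0 °C; aq NH4Cl; then pyridinium p-toluenesulfonate (10 mol %), CH2Cl2, rt
Reagents that add atoms: none
Why: Borohydride reduction of the aryl ketone and acid-catalysed lactonisation of the γ-hydroxy ester turn the remaining ester into a lactone that can take up exactly one aryllithium with no free ketone present; the new carbinol centre is left uncontrolled on purpose because step 11 equilibrates it.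

**Step 6**
Reactants: 12 5'-bromo-2'-hydroxyacetophenone
Product: 13 1-[2-(benzyloxy)-5-bromophenyl]ethan-1-one
Conditions: BnBr, K2CO3, DMF, 60 °C
Reagents that add atoms: benzyl bromide, BrCc1ccccc1
Why: Williamson ether synthesis on the phenoxide with a benzylic bromide; carbonate is too weak to enolise the methyl ketone.

**Step 7**
Reactants: 13 1-[2-(benzyloxy)-5-bromophenyl]ethan-1-one; 14 4-(benzyloxy)benzyl chloride
Product: 17 1-(benzyloxy)-2-[(1E)-1-[4-(benzyloxy)phenyl]prop-1-en-2-yl]-4-bromobenzene, via benzylic Grignard reagent 15 (not isolated), via tertiary alcohol 16 (not isolated)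
Conditions: 14, Mg, THF, 0 °C (slow addition); 13, 0 °C → rt; aq NH4Cl; then TsOH·H2O (5 mol %), toluene, 80 °C; recrystallisation
Reagents that add atoms: none
Why: Grignard 1,2-addition of the benzylic magnesium reagent to the aryl methyl ketone followed by acid-catalysed E1 dehydration under equilibrating conditions should favour the conjugated trisubstituted alkene with the two aryl groups trans (E), which is taken to geometric purity by recrystallisation; the transient carbinol centre is destroyed again.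

**Step 8**
Reactants: 17 1-(benzyloxy)-2-[(1E)-1-[4-(benzyloxy)phenyl]prop-1-en-2-yl]-4-bromobenzene
Product: 18 1-(benzyloxy)-2-[(2R)-1-[4-(benzyloxy)phenyl]propan-2-yl]-4-bromobenzene
Conditions: H2 (50 bar), [Ir(cod)(L)]BArF (1 mol %), CH2Cl2, rt; L = (S)-4-tert-butyl-2-[2-(di-o-tolylphosphanyl)phenyl]-4,5-dihydro-1,3-oxazole, cod = cycloocta-1,5-diene, BArF = B[3,5-(CF3)2C6H3]4
Reagents that add atoms: none
Why: Iridium-catalysed asymmetric hydrogenation of an unfunctionalised (E)-1,2-diarylpropene with a chiral phosphinooxazoline ligand: the ligand pocket selects the alkene face to which H2 is delivered and so sets Cα as R, and this homogeneous catalyst leaves aryl bromide and benzyl ethers untouched.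

**Step 9**
Reactants: 18 1-(benzyloxy)-2-[(2R)-1-[4-(benzyloxy)phenyl]propan-2-yl]-4-bromobenzene; 11 (3R,4S)-5-[4-(benzyloxy)phenyl]-3,4-dimethyloxolan-2-one
Product: 21 (2R,3S)-1-{4-(benzyloxy)-3-[(2R)-1-[4-(benzyloxy)phenyl]propan-2-yl]phenyl}-4-[4-(benzyloxy)phenyl]-4-hydroxy-2,3-dimethylbutan-1-one (both C4 epimers), via aryllithium 19 (not isolated), via lithium lactolate 20 (not isolated)
Conditions: 18, n-BuLi (1.05 equiv), THF, −78 °C, 30 min; cannulate into 11 (1.2 equiv), THF, −78 °C; sat. aq NH4Cl at −78 °C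
Reagents that add atoms: none
Why: Bromine–lithium exchange followed by a single nucleophilic acyl addition to the γ-lactone: lactolate 20 should persist at −78 °C, so the aryl ketone appears only on quench, and C3, C4 and Cα are not involved.

**Step 10**
Reactants: 21 (2R,3S)-1-{4-(benzyloxy)-3-[(2R)-1-[4-(benzyloxy)phenyl]propan-2-yl]phenyl}-4-[4-(benzyloxy)phenyl]-4-hydroxy-2,3-dimethylbutan-1-one
Product: 22 (2R,3S)-1-{4-(benzyloxy)-3-[(2R)-1-[4-(benzyloxy)phenyl]propan-2-yl]phenyl}-4-[4-(benzyloxy)phenyl]-2,3-dimethylbutane-1,4-diol (mixture of C1 and C4 epimers)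
Conditions: NaBH4, MeOH/THF (1:1), 0 °C → rt
Reagents that add atoms: none
Why: Borohydride reduction of the aryl ketone under mild conditions gives the 1,4-diol; the new carbinol centre is formed without control because both carbinols are erased in step 11.

**Step 11**
Reactants: 22 (2R,3S)-1-{4-(benzyloxy)-3-[(2R)-1-[4-(benzyloxy)phenyl]propan-2-yl]phenyl}-4-[4-(benzyloxy)phenyl]-2,3-dimethylbutane-1,4-diol (epimer mixture)
Product: 23 (2S,3S,4R,5R)-2-[4-(benzyloxy)phenyl]-5-{4-(benzyloxy)-3-[(2R)-1-[4-(benzyloxy)phenyl]propan-2-yl]phenyl}-3,4-dimethyloxolane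
Conditions: BF3·OEt2 (0.3 equiv), CH2Cl2, −20 °C → rt, until the isomer composition no longer changes; Et3N quench
Reagents that add atoms: none
Why: BF3 ionises either benzylic hydroxyl to a cation delocalised into its para-benzyloxy ring (para-quinoid oxocarbenium form), and the other hydroxyl traps it to make the O1–C bond. The closest known reaction type is the acid cyclodehydration of 1,4-diarylbutane-1,4-diols together with the acid epimerisation of 2,5-diaryloxolane lignans. The oxolane closes in a 5-exo-trig mode onto the trigonal cationic carbon. C2 is controlled by the methyl on C3 and C5 by the methyl on C4: closure is preferred anti to the adjacent methyl, and any isomer with an aryl cis to its methyl should re-ionise at that benzylic C–O bond and reclose until the 2,3-trans/4,5-trans arrangement is reached. The step needs thermodynamic diastereoselection at C2 and C5 without loss of C3, C4 or Cα, and O-capture in preference to Friedel–Crafts capture; the first is secured by the fixed cis-3,4-dimethyl pair, which leaves one face free for both aryls, the second by rings A and B, whose carbons within reach of the cation are meta to the ring oxygen and so not activated.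

**Step 12**
Reactants: 23 (2S,3S,4R,5R)-2-[4-(benzyloxy)phenyl]-5-{4-(benzyloxy)-3-[(2R)-1-[4-(benzyloxy)phenyl]propan-2-yl]phenyl}-3,4-dimethyloxolane
Product: 24 4-[(2S,3S,4R,5R)-5-{4-hydroxy-3-[(2R)-1-(4-hydroxyphenyl)propan-2-yl]phenyl}-3,4-dimethyloxolan-2-yl]phenol (CNP0232576.1)
Conditions: H2 (1 atm), 10% Pd/C, EtOAc, rt; stopped at complete debenzylation
Reagents that add atoms: none
Why: Catalytic hydrogenolysis of aryl benzyl ethers, which are cleaved far faster than the oxolane's own benzylic C–O bonds under neutral conditions at 1 atm, so the ring and all five stereocentres should survive if the reaction is stopped at full debenzylation.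

**Compound list**

1 | meso-2,3-dimethylsuccinic acid, (2R,3S)-2,3-dimethylbutanedioic acid | C[C@@H](C(=O)O)[C@H](C)C(=O)O | starting material
2 | meso-2,3-dimethylsuccinic anhydride, (3R,4S)-3,4-dimethyloxolane-2,5-dione | C[C@@H](C1=O)[C@H](C)C(=O)O1 | intermediate
3 | (2S,3R)-4-methoxy-2,3-dimethyl-4-oxobutanoic acid | C[C@@H](C(=O)OC)[C@H](C)C(=O)O | intermediate
4 | methyl (2R,3S)-4-(1H-imidazol-1-yl)-2,3-dimethyl-4-oxobutanoate | C[C@@H](C(=O)OC)[C@H](C)C(=O)n1ccnc1 | intermediate (not isolated)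
5 | methyl (2R,3S)-4-[methoxy(methyl)amino]-2,3-dimethyl-4-oxobutanoate | C[C@@H](C(=O)OC)[C@H](C)C(=O)N(C)OC | intermediate
6 | 1-(benzyloxy)-4-bromobenzene | Brc1ccc(OCc2ccccc2)cc1 | starting material
7 | [4-(benzyloxy)phenyl]magnesium bromide | Br[Mg]c1ccc(OCc2ccccc2)cc1 | intermediate (not isolated)
8 | bromomagnesium alkoxide of methyl (2R,3S)-4-[4-(benzyloxy)phenyl]-4-hydroxy-4-[methoxy(methyl)amino]-2,3-dimethylbutanoate (C4 unassigned) | C[C@@H](C(=O)OC)[C@H](C)C(O[Mg]Br)(N(C)OC)c1ccc(OCc2ccccc2)cc1 | intermediate (not isolated)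
9 | methyl (2R,3S)-4-[4-(benzyloxy)phenyl]-2,3-dimethyl-4-oxobutanoate | C[C@@H](C(=O)OC)[C@H](C)C(=O)c1ccc(OCc2ccccc2)cc1 | intermediate
10 | methyl (2R,3S)-4-[4-(benzyloxy)phenyl]-4-hydroxy-2,3-dimethylbutanoate (both C4 epimers) | C[C@@H](C(=O)OC)[C@H](C)C(O)c1ccc(OCc2ccccc2)cc1 | intermediate (not isolated)
11 | (3R,4S)-5-[4-(benzyloxy)phenyl]-3,4-dimethyloxolan-2-one (3,4-cis; both C5 epimers) | C[C@@H](C1=O)[C@H](C)C(c2ccc(OCc3ccccc3)cc2)O1 | intermediate
12 | 5'-bromo-2'-hydroxyacetophenone | CC(=O)c1cc(Br)ccc1O | starting material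
13 | 1-[2-(benzyloxy)-5-bromophenyl]ethan-1-one | CC(=O)c1cc(Br)ccc1OCc1ccccc1 | intermediate
14 | 4-(benzyloxy)benzyl chloride | ClCc1ccc(OCc2ccccc2)cc1 | starting material
15 | [4-(benzyloxy)benzyl]magnesium chloride | Cl[Mg]Cc1ccc(OCc2ccccc2)cc1 | intermediate (not isolated)
16 | 2-[2-(benzyloxy)-5-bromophenyl]-1-[4-(benzyloxy)phenyl]propan-2-ol (racemic) | CC(O)(Cc1ccc(OCc2ccccc2)cc1)c1cc(Br)ccc1OCc1ccccc1 | intermediate (not isolated)
17 | 1-(benzyloxy)-2-[(1E)-1-[4-(benzyloxy)phenyl]prop-1-en-2-yl]-4-bromobenzene | C/C(=C\c1ccc(OCc2ccccc2)cc1)c1cc(Br)ccc1OCc1ccccc1 | intermediate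
18 | 1-(benzyloxy)-2-[(2R)-1-[4-(benzyloxy)phenyl]propan-2-yl]-4-bromobenzene | C[C@H](Cc1ccc(OCc2ccccc2)cc1)c1cc(Br)ccc1OCc1ccccc1 | intermediate
19 | {4-(benzyloxy)-3-[(2R)-1-[4-(benzyloxy)phenyl]propan-2-yl]phenyl}lithium | [Li]c1ccc(OCc2ccccc2)c(c1)[C@H](C)Cc1ccc(OCc2ccccc2)cc1 | intermediate (not isolated)
20 | lithium (3R,4S)-2-{4-(benzyloxy)-3-[(2R)-1-[4-(benzyloxy)phenyl]propan-2-yl]phenyl}-5-[4-(benzyloxy)phenyl]-3,4-dimethyloxolan-2-olate (C2 and C5 unassigned) | C[C@@H](C1(O[Li])c2ccc(OCc3ccccc3)c([C@H](C)Cc3ccc(OCc4ccccc4)cc3)c2)[C@H](C)C(c2ccc(OCc3ccccc3)cc2)O1 | intermediate (not isolated)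
21 | (2R,3S)-1-{4-(benzyloxy)-3-[(2R)-1-[4-(benzyloxy)phenyl]propan-2-yl]phenyl}-4-[4-(benzyloxy)phenyl]-4-hydroxy-2,3-dimethylbutan-1-one (both C4 epimers) | C[C@@H](C(=O)c1ccc(OCc2ccccc2)c([C@H](C)Cc2ccc(OCc3ccccc3)cc2)c1)[C@H](C)C(O)c1ccc(OCc2ccccc2)cc1 | intermediate
22 | (2R,3S)-1-{4-(benzyloxy)-3-[(2R)-1-[4-(benzyloxy)phenyl]propan-2-yl]phenyl}-4-[4-(benzyloxy)phenyl]-2,3-dimethylbutane-1,4-diol (mixture of C1 and C4 epimers) | OC(c1ccc(OCc2ccccc2)c([C@H](C)Cc2ccc(OCc3ccccc3)cc2)c1)[C@H](C)[C@H](C)C(O)c1ccc(OCc2ccccc2)cc1 | intermediate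
23 | (2S,3S,4R,5R)-2-[4-(benzyloxy)phenyl]-5-{4-(benzyloxy)-3-[(2R)-1-[4-(benzyloxy)phenyl]propan-2-yl]phenyl}-3,4-dimethyloxolane | C[C@@H]1[C@H](C)[C@@H](c2ccc(OCc3ccccc3)cc2)O[C@H]1c1ccc(OCc2ccccc2)c([C@H](C)Cc2ccc(OCc3ccccc3)cc2)c1 | intermediate
24 | 4-[(2S,3S,4R,5R)-5-{4-hydroxy-3-[(2R)-1-(4-hydroxyphenyl)propan-2-yl]phenyl}-3,4-dimethyloxolan-2-yl]phenol | C[C@@H]1[C@H](C)[C@@H](c2ccc(O)cc2)O[C@H]1c1ccc(O)c([C@H](C)Cc2ccc(O)cc2)c1 | target

**Step count and risks**

Total step count: 12. Longest linear sequence: 9 steps (steps 1–5, then 9–12); the ring A branch (steps 6–8) joins at step 9.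

Steps most likely to fail:

**Step 11 (key step).** The epimer equilibrium may be reached only slowly. The open-chain benzylic cation may also lose a proton from C3 or C4 to give a styrene, which would scramble the methyl-bearing centres, or it may arylate a second molecule. The fallback sets out from hydroxy ketone 21 and returns at 23. The ring is closed one oxidation level higher by ionic hydrogenation (Et3SiH, BF3·OEt2, CH2Cl2, −78 °C) of the cyclic oxocarbenium ion that 21 forms on activation. This should give (3S,4R)-2-[4-(benzyloxy)phenyl]-5-{4-(benzyloxy)-3-[(2R)-1-[4-(benzyloxy)phenyl]propan-2-yl]phenyl}-3,4-dimethyloxolane as a mixture of C2/C5 epimers F1, with no acyclic benzylic cation formed next to C3 or C4. A separate, known acid epimerisation of the closed ring (TsOH·H2O, CH2Cl2, rt) then leads to 23.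

**Step 8.** The ortho-benzyloxy group twists ring A out of conjugation and may bind iridium, so turnover may stall or facial discrimination may be poor. Trace acid may also shift or isomerise the double bond before reduction. The fallback replaces catalyst control by auxiliary control; it sets out from ketone 13, uses 14 as the electrophile, and returns at 18.
- Willgerodt–Kindler reaction of 13 (S8, morpholine, 130 °C) gives 2-[2-(benzyloxy)-5-bromophenyl]-1-(morpholin-4-yl)ethane-1-thione F2.
- Hydrolysis (KOH, EtOH/H2O, reflux; acidification) gives [2-(benzyloxy)-5-bromophenyl]acetic acid F3.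
- Acylation (pivaloyl chloride, Et3N, LiCl, (4R)-4-benzyl-1,3-oxazolidin-2-one, THF) gives (4R)-4-benzyl-3-{[2-(benzyloxy)-5-bromophenyl]acetyl}-1,3-oxazolidin-2-one F4.
- Oxazolidinone-auxiliary (Evans) alkylation (NaN(SiMe3)2, THF, −78 °C; 14, Bu4NI cat., −78 → −30 °C) should take place on the enolate face away from the 4-benzyl group and give (4R)-4-benzyl-3-{(2R)-2-[2-(benzyloxy)-5-bromophenyl]-3-[4-(benzyloxy)phenyl]propanoyl}-1,3-oxazolidin-2-one F5.
- LiBH4 (THF/MeOH, 0 °C) gives (2R)-2-[2-(benzyloxy)-5-bromophenyl]-3-[4-(benzyloxy)phenyl]propan-1-ol F6.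
- TsCl, Et3N and DMAP give (2R)-2-[2-(benzyloxy)-5-bromophenyl]-3-[4-(benzyloxy)phenyl]propyl 4-methylbenzenesulfonate F7.
- LiEt3BH (THF, 0 °C → rt) replaces the sulfonate by hydride and gives 18.

**Step 9.** The lactolate may collapse early and take up a second aryllithium. The aryllithium may instead deprotonate C3 of the lactone, which would epimerise it towards the trans-dimethyl series. Bromine–lithium exchange may be incomplete. The fallback changes the acyl acceptor; it sets out from lactone 11 and returns at 21.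
- Ring opening with MeNHOMe·HCl and i-PrMgCl (THF, −20 °C) gives (2R,3S)-4-[4-(benzyloxy)phenyl]-4-hydroxy-N-methoxy-N,2,3-trimethylbutanamide F8.
- Immediate silylation (TBSCl, imidazole, DMF) gives (2R,3S)-4-[4-(benzyloxy)phenyl]-4-[(tert-butyldimethylsilyl)oxy]-N-methoxy-N,2,3-trimethylbutanamide F9.
- Aryllithium 19 (THF, −78 °C) adds once to this Weinreb amide and gives (2R,3S)-1-{4-(benzyloxy)-3-[(2R)-1-[4-(benzyloxy)phenyl]propan-2-yl]phenyl}-4-[4-(benzyloxy)phenyl]-4-[(tert-butyldimethylsilyl)oxy]-2,3-dimethylbutan-1-one F10.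
- Bu4NF buffered with AcOH (THF, 0 °C) removes the silyl group and gives 21.

**Further compounds**

F1 | step 11 | (3S,4R)-2-[4-(benzyloxy)phenyl]-5-{4-(benzyloxy)-3-[(2R)-1-[4-(benzyloxy)phenyl]propan-2-yl]phenyl}-3,4-dimethyloxolane, mixture of C2/C5 epimers | C[C@@H]1[C@H](C)C(c2ccc(OCc3ccccc3)cc2)OC1c1ccc(OCc2ccccc2)c([C@H](C)Cc2ccc(OCc3ccccc3)cc2)c1
F2 | step 8 | 2-[2-(benzyloxy)-5-bromophenyl]-1-(morpholin-4-yl)ethane-1-thione | S=C(Cc1cc(Br)ccc1OCc1ccccc1)N1CCOCC1
F3 | step 8 | [2-(benzyloxy)-5-bromophenyl]acetic acid | OC(=O)Cc1cc(Br)ccc1OCc1ccccc1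
F4 | step 8 | (4R)-4-benzyl-3-{[2-(benzyloxy)-5-bromophenyl]acetyl}-1,3-oxazolidin-2-one | O=C(Cc1cc(Br)ccc1OCc1ccccc1)N1[C@H](Cc2ccccc2)COC1=O
F5 | step 8 | (4R)-4-benzyl-3-{(2R)-2-[2-(benzyloxy)-5-bromophenyl]-3-[4-(benzyloxy)phenyl]propanoyl}-1,3-oxazolidin-2-one | O=C([C@H](Cc1ccc(OCc2ccccc2)cc1)c1cc(Br)ccc1OCc1ccccc1)N1[C@H](Cc2ccccc2)COC1=O
F6 | step 8 | (2R)-2-[2-(benzyloxy)-5-bromophenyl]-3-[4-(benzyloxy)phenyl]propan-1-ol | OC[C@H](Cc1ccc(OCc2ccccc2)cc1)c1cc(Br)ccc1OCc1ccccc1
F7 | step 8 | (2R)-2-[2-(benzyloxy)-5-bromophenyl]-3-[4-(benzyloxy)phenyl]propyl 4-methylbenzenesulfonate | Cc1ccc(cc1)S(=O)(=O)OC[C@H](Cc1ccc(OCc2ccccc2)cc1)c1cc(Br)ccc1OCc1ccccc1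
F8 | step 9 | (2R,3S)-4-[4-(benzyloxy)phenyl]-4-hydroxy-N-methoxy-N,2,3-trimethylbutanamide (both C4 epimers) | C[C@@H](C(=O)N(C)OC)[C@H](C)C(O)c1ccc(OCc2ccccc2)cc1
F9 | step 9 | (2R,3S)-4-[4-(benzyloxy)phenyl]-4-[(tert-butyldimethylsilyl)oxy]-N-methoxy-N,2,3-trimethylbutanamide (both C4 epimers) | C[C@@H](C(=O)N(C)OC)[C@H](C)C(O[Si](C)(C)C(C)(C)C)c1ccc(OCc2ccccc2)cc1
F10 | step 9 | (2R,3S)-1-{4-(benzyloxy)-3-[(2R)-1-[4-(benzyloxy)phenyl]propan-2-yl]phenyl}-4-[4-(benzyloxy)phenyl]-4-[(tert-butyldimethylsilyl)oxy]-2,3-dimethylbutan-1-one (both C4 epimers) | C[C@@H](C(=O)c1ccc(OCc2ccccc2)c([C@H](C)Cc2ccc(OCc3ccccc3)cc2)c1)[C@H](C)C(O[Si](C)(C)C(C)(C)C)c1ccc(OCc2ccccc2)cc1
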